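**Retrosynthetic overview**
- The strategy rests on the side chain: its ten carbons are an unbroken geranyl skeleton (C1 = ArOCH2, C2–C5 plus one oxygen = the oxolane, C6=C7(CH3)2 = the 2-methylprop-1-enyl group), and the ring O–C5 bond is a prenyl-type allylic ether bond whose allyl unit ends at the non-stereogenic gem-dimethyl carbon C7.
- That O–C5 bond is cut with 1,3-allylic transposition, which leads back to an open-chain (2S,3R)-2,3,7-triol with a 5E alkene that already carries the coumarin on O1.
- The triol comes from a (2S,3S)-2,3-epoxide by water attack at C3, and the epoxide ether from Mitsunobu coupling of isofraxidin with a (2S,3S)-epoxy-5E-ene-1,7-diol.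
- The epoxy diol comes from geranyl acetate by distal epoxidation, selenide opening with selenoxide elimination, deacetylation and Sharpless asymmetric epoxidation.
- Ring order: the coumarin is bought intact, the oxirane is made in step 4 and opened in step 6, and the oxolane is closed last in step 7.

Key step: step 7

Remark: chain carbons are numbered C1–C7 along the geranyl skeleton, which coincides with the oxolane numbering C2–C5. Geranyl acetate and isofraxidin are assumed to be purchasable. The C6 centre of compounds 2–4 is racemic and is removed in step 2.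

**Route**

Step 1
Reactants: 1 geranyl acetate
Product: 2 6,7-epoxygeranyl acetate (racemic at C6)
Conditions: mCPBA (1.05 equiv), NaHCO3, CH2Cl2, 0 °C
Reagents that add atoms: mCPBA, OOC(=O)c1cccc(Cl)c1
Why: Prilezhaev epoxidation should select the electron-rich distal 6,7-alkene because the 2,3-alkene is deactivated by the allylic acetoxy group; the new C6 centre is racemic, which is harmless since it becomes sp2 in step 2.

Step 2
Reactants: 2 6,7-epoxygeranyl acetate
Product: 5 (2E,5E)-7-hydroxy-3,7-dimethylocta-2,5-dien-1-yl acetate, via hydroxy selenide 3 (not isolated), via selenoxide 4 (not isolated)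
Conditions: (PhSe)2, NaBH4, EtOH, rt to 50 °C; then 30% H2O2 (excess), THF, 0 °C to rt
Reagents that add atoms: none
Why: In this Sharpless-type epoxide-to-allylic-alcohol transposition the selenolate should open the oxirane by SN2 at the less hindered secondary C6, and the selenoxide then undergoes syn elimination that can only take a hydrogen from C5 (C7 has none), giving the E-5,6-alkene and the tertiary C7 alcohol and erasing the C6 centre.

Step 3
Reactants: 5 (2E,5E)-7-hydroxy-3,7-dimethylocta-2,5-dien-1-yl acetate
Product: 6 (2E,5E)-3,7-dimethylocta-2,5-diene-1,7-diol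
Conditions: K2CO3 (cat.), MeOH, rt
Reagents that add atoms: none
Why: Base-catalysed transesterification should free the primary allylic alcohol without touching the alkenes or the tertiary alcohol, and it also converges any material that lost its acetate in step 2.

Step 4
Reactants: 6 (2E,5E)-3,7-dimethylocta-2,5-diene-1,7-diol
Product: 7 (2S,3S)-2,3-epoxy-3,7-dimethyloct-5E-ene-1,7-diol
Conditions: Ti(OiPr)4 (0.3 equiv), L-(+)-DET (0.36 equiv), TBHP (in decane), 4 Å MS, CH2Cl2, −20 °C
Reagents that add atoms: tert-butyl hydroperoxide, CC(C)(C)OO
Why: In the Sharpless asymmetric epoxidation only the primary allylic alcohol with its trisubstituted E alkene reacts at a useful rate (tertiary allylic alcohols are very poor substrates), and the L-(+)-tartrate catalyst should deliver oxygen to the face that gives the (2S,3S)-epoxide, as with geraniol, so C2 and C3 are set together under catalyst control.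

Step 5
Reactants: 7 (2S,3S)-2,3-epoxy-3,7-dimethyloct-5E-ene-1,7-diol; 8 isofraxidin (7-hydroxy-6,8-dimethoxycoumarin)
Product: 9 7-{[(2S,3S)-3-[(E)-4-hydroxy-4-methylpent-2-enyl]-3-methyloxiran-2-yl]methoxy}-6,8-dimethoxycoumarin
Conditions: PPh3, DIAD, THF, 0 °C to rt
Reagents that add atoms: none
Why: In this Mitsunobu etherification the acidic coumarin 7-OH should displace the activated primary C1 oxyphosphonium by SN2 at a carbon remote from both stereocentres, while the tertiary C7 alcohol cannot be activated and the oxirane is inert under these neutral conditions.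

Step 6
Reactants: 9 epoxy ether
Product: 10 7-{[(2S,3R,5E)-2,3,7-trihydroxy-3,7-dimethyloct-5-enyl]oxy}-6,8-dimethoxycoumarin
Conditions: HClO4 (about 0.05 M), THF–H2O 3:1, 0 °C, then NaHCO3
Reagents that add atoms: water, O
Why: In this acid-catalysed epoxide hydrolysis of borderline SN2 type, water should attack the protonated oxirane at the tertiary C3 (the carbon best able to carry charge and farther from the electron-withdrawing aryloxymethyl group) with inversion, so the C2–O bond is kept as (2S) and C3 becomes the (3R) carbinol; cold dilute acid and a short reaction time are chosen to leave the tertiary allylic C7 alcohol un-ionised, and the E geometry of C5=C6 keeps the C7 hydroxyl from reaching the oxirane.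

Step 7
Reactants: 10 (2S,3R)-triol
Product: 11 7-{[(2S,3R,5R)-3-hydroxy-3-methyl-5-(2-methylprop-1-enyl)oxolan-2-yl]methoxy}-6,8-dimethoxycoumarin (target)
Conditions: Ph3PAuCl (2 mol%), AgOTf (2 mol%), 4 Å MS, CH2Cl2, 0 °C to rt
Reagents that add atoms: none
Why: Cationic gold(I) should bind the C5=C6 alkene, the C2 hydroxyl adds anti to C5, and the resulting alkylgold species expels the C7 hydroxyl as water, so that the O–C5 bond forms, the alkene moves to C6=C7 and the catalyst is released in a formal dehydrative SN2' cycloetherification. The closest known reactions are the gold(I)-catalysed cyclisation of monoallylic diols to 2-alkenyl oxolanes and oxanes and the acid-mediated closure of a 5-ene-1,7-diol to rose oxide, which creates the same 2-methylprop-1-enyl ether by the same transposition. The oxolane is closed in the 5-exo-trig mode by O–C5 bond formation. C5 is set by substrate control from C2 and C3 through a chair-like transition state that holds the C2 CH2OAr group and the C3 hydroxyl equatorial with only the C3 methyl axial, which should place the alkenyl group trans to CH2OAr and cis to the C3 hydroxyl, i.e. (5R), whereas the epimer would need both CH2OAr and OH axial; C2 and C3 are not touched. The step needs site selectivity among three hydroxyls, and the substrate secures it: O1 is already an aryl ether so no oxane can form, the C3 hydroxyl could only give an oxetane or a ring containing an E alkene, the tertiary allylic C7 hydroxyl is the only one that can leave and is non-stereogenic, and both positions ortho to the aryl ether oxygen carry methoxy groups so Friedel–Crafts capture of the allyl unit is blocked.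

**Compound list**
1 | geranyl acetate | CC(=O)OC/C=C(\C)CCC=C(C)C | starting material
2 | 6,7-epoxygeranyl acetate (racemic at C6) | CC(=O)OC/C=C(\C)CCC1OC1(C)C | intermediate
3 | (2E)-7-hydroxy-3,7-dimethyl-6-(phenylselanyl)oct-2-en-1-yl acetate (racemic at C6) | CC(=O)OC/C=C(\C)CCC([Se]c1ccccc1)C(C)(C)O | intermediate (not isolated)
4 | selenoxide of 3 | CC(=O)OC/C=C(\C)CCC([Se](=O)c1ccccc1)C(C)(C)O | intermediate (not isolated)
5 | (2E,5E)-7-hydroxy-3,7-dimethylocta-2,5-dien-1-yl acetate | CC(=O)OC/C=C(\C)C/C=C/C(C)(C)O | intermediate
6 | (2E,5E)-3,7-dimethylocta-2,5-diene-1,7-diol | OC/C=C(\C)C/C=C/C(C)(C)O | intermediate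
7 | (2S,3S)-2,3-epoxy-3,7-dimethyloct-5E-ene-1,7-diol | OC[C@@H]1O[C@@]1(C)C/C=C/C(C)(C)O | intermediate
8 | isofraxidin (7-hydroxy-6,8-dimethoxycoumarin) | COc1cc2ccc(=O)oc2c(OC)c1O | starting material
9 | 7-{[(2S,3S)-3-[(E)-4-hydroxy-4-methylpent-2-enyl]-3-methyloxiran-2-yl]methoxy}-6,8-dimethoxycoumarin | COc1cc2ccc(=O)oc2c(OC)c1OC[C@@H]1O[C@@]1(C)C/C=C/C(C)(C)O | intermediate
10 | 7-{[(2S,3R,5E)-2,3,7-trihydroxy-3,7-dimethyloct-5-enyl]oxy}-6,8-dimethoxycoumarin | COc1cc2ccc(=O)oc2c(OC)c1OC[C@H](O)[C@](C)(O)C/C=C/C(C)(C)O | intermediate
11 | 7-{[(2S,3R,5R)-3-hydroxy-3-methyl-5-(2-methylprop-1-enyl)oxolan-2-yl]methoxy}-6,8-dimethoxycoumarin (CNP0086110.2) | COc1cc2ccc(=O)oc2c(OC)c1OC[C@@H]1O[C@@H](C=C(C)C)C[C@@]1(C)O | target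

**Step count**
Total steps: 7. Longest linear sequence: 7 steps (1 to 11); isofraxidin 8 enters at step 5.

**Steps most likely to fail**

Step 7. The chair preference may give only modest facial selectivity at C5, and the tertiary allylic alcohol may instead lose water to a 1,3-diene. The fallback sets out from 9 and returns at 11, and it puts C5 under catalyst control through a π-allylpalladium intermediate. The only free hydroxyl of 9 is acetylated (Ac2O, Et3N, DMAP, CH2Cl2) to the tertiary allylic acetate F1. The oxirane of F1 is hydrolysed as in step 6 to the (2S,3R)-diol acetate F2. F2 is then closed by Tsuji–Trost allylic etherification (Pd2(dba)3·CHCl3, a C2-symmetric DACH-phenyl diphosphine ligand whose enantiomer is chosen in a matched/mismatched screen, Et3N, CH2Cl2, rt). The C2 hydroxyl should attack the allyl terminus C5 in the 5-exo mode to give 11.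

Step 6. Under mineral acid the opening at C3 may drift toward SN1 and erode the C3 configuration, and the C7 allylic alcohol may ionise prematurely. The fallback sets out from 9 and returns at 10. Buffered acetolysis (AcOH, NaOAc, rt to 40 °C) is too weakly acidic to ionise the tertiary allylic alcohol and should open the oxirane at C3 with inversion to the hydroxy acetate F3; acyl migration to the C2 oxygen would be harmless. Mild methanolysis (K2CO3, MeOH, 0 °C, acidic work-up to re-close any opened lactone) then gives 10.

Step 5. The phenol is flanked by two methoxy groups, so the SN2 step may be slow enough for the activated alcohol to be diverted to alkylation of the hydrazide. The fallback sets out from 7 and returns at 9. The primary hydroxyl is sulfonylated selectively (TsCl, Et3N, cat. DMAP, CH2Cl2, 0 °C; the tertiary alcohol does not react) to the epoxy tosylate F4. Williamson etherification with 8 (Cs2CO3, DMF, rt) then displaces the primary tosylate; attack on the oxirane is disfavoured because C3 is fully substituted.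

**Further compounds**
F1 | step 7 | C7 acetate of epoxy ether 9 | COc1cc2ccc(=O)oc2c(OC)c1OC[C@@H]1O[C@@]1(C)C/C=C/C(C)(C)OC(C)=O
F2 | step 7 | (2S,3R)-2,3-diol C7 acetate | COc1cc2ccc(=O)oc2c(OC)c1OC[C@H](O)[C@](C)(O)C/C=C/C(C)(C)OC(C)=O
F3 | step 6 | (2S,3R)-3-acetoxy-2,7-diol | COc1cc2ccc(=O)oc2c(OC)c1OC[C@H](O)[C@](C)(OC(C)=O)C/C=C/C(C)(C)O
F4 | step 5 | C1 tosylate of epoxy diol 7 | Cc1ccc(cc1)S(=O)(=O)OC[C@@H]1O[C@@]1(C)C/C=C/C(C)(C)O
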